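**Plan**

- Retrosynthesis cuts, in this order: the furan O1–C2 bond (with the aromatising oxidation undone), the ester C–O bond, the bond between the alkene carbon and the carbinol carbon (as a vinyl–acyl bond), and the benzylic CH2–alkyne bond.
- Enabling feature: furan O1, C2, C3, C4 and C5 are the hydroxymethyl oxygen, the benzylic carbon, the two alkene carbons and the hydroxymethyl carbon of a (2E)-1-aryl-3-(hydroxymethyl)alk-2-ene. The benzylic carbon becomes electrophilic once the 2,5-dihydroxyphenyl ring it carries is oxidised to the quinone and tautomerises to the ortho-quinone methide.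
- Forward: silylated benzyl bromide plus propargyl alcohol gives the alkynol; syn-hydrostannation/iodination gives the vinyl iodide; acylation with a Weinreb amide gives the enone; reduction, esterification and desilylation follow. The furan, the only ring made, closes in the last step.
- Stereochemistry: the carbinol centre (R) comes from (S)-CBS reduction of the enone and the acyl centre (R) from (R)-2-methylbutanoic acid. The alkene geometry (CH2OH cis to the benzylic CH2) comes from the syn-hydrostannation and is kept through iodination and I/Li exchange.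

Key step: step 12

Remark: in the text the furan atoms are called O1, C2 (aryl-bearing), C3, C4 (chain-bearing) and C5, whereas the systematic names number the ring from the other side; TBS = tert-butyldimethylsilyl.

**Route**

Step 1
Reactants: 1 2,5-dihydroxybenzaldehyde
Product: 2 2,5-bis(tert-butyldimethylsilyloxy)benzaldehyde
Conditions: TBSCl (2.5 equiv), imidazole (5 equiv), DMF, 0 °C to rt
Reagents that add atoms: tert-butyldimethylsilyl chloride, CC(C)(C)[Si](C)(C)Cl
Why: Imidazole-promoted silylation of phenols should cap both hydroxyls (the hydrogen-bonded ortho one more slowly) as ethers that tolerate the organometallic steps and fall to fluoride at the end.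

Step 2
Reactants: 2 2,5-bis(tert-butyldimethylsilyloxy)benzaldehyde
Product: 3 [2,5-bis(tert-butyldimethylsilyloxy)phenyl]methanol
Conditions: NaBH4, EtOH/THF (1:1), 0 °C, short reaction time; water
Reagents that add atoms: none
Why: Borohydride reduction of an aryl aldehyde is routine, and a short time at 0 °C should keep the ortho silyl group from migrating to the new alkoxide.

Step 3
Reactants: 3 [2,5-bis(tert-butyldimethylsilyloxy)phenyl]methanol
Product: 4 2-(bromomethyl)-1,4-bis(tert-butyldimethylsilyloxy)benzene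
Conditions: CBr4, PPh3, CH2Cl2, 0 °C; used promptly
Reagents that add atoms: carbon tetrabromide, BrC(Br)(Br)Br
Why: The Appel bromination is neutral, so the benzylic bromide should form without loss of the aryl silyl ethers.

Step 4
Reactants: 4 2-(bromomethyl)-1,4-bis(tert-butyldimethylsilyloxy)benzene; 5 propargyl alcohol (prop-2-yn-1-ol)
Product: 7 4-[2,5-bis(tert-butyldimethylsilyloxy)phenyl]but-2-yn-1-ol, via propargyl alcohol dimagnesium salt 6 (not isolated)
Conditions: 5 (2.0 equiv), EtMgBr (4.0 equiv), THF, 0 °C to rt; CuCl (10 mol%), then 4, 50 °C; aq. NH4Cl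
Reagents that add atoms: none
Why: Copper-catalysed coupling of an alkynylmagnesium halide with a benzylic bromide is a standard sp–sp3 bond formation in which the acetylide carbon, not the magnesium alkoxide, is alkylated, and aryl silyl ethers tolerate Grignard reagents.

Step 5
Reactants: 7 4-[2,5-bis(tert-butyldimethylsilyloxy)phenyl]but-2-yn-1-ol
Product: 9 (E)-4-[2,5-bis(tert-butyldimethylsilyloxy)phenyl]-2-iodobut-2-en-1-ol, via vinylstannane 8 (not isolated)
Conditions: Bu3SnH (1.2 equiv), PdCl2(PPh3)2 (2 mol%), THF, 0 °C to rt; then I2 (1.3 equiv), CH2Cl2, 0 °C; aq. Na2S2O3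
Reagents that add atoms: iodine, II
Why: Palladium-catalysed hydrostannation adds H and Sn syn, with the propargylic hydroxyl expected to steer tin to the neighbouring carbon, and iododestannylation keeps the geometry, so CH2OH and the benzylic CH2 should end up cis; any regioisomeric iodide is removed by chromatography.

Step 6
Reactants: 9 (E)-4-[2,5-bis(tert-butyldimethylsilyloxy)phenyl]-2-iodobut-2-en-1-ol
Product: 10 tert-butyl{[(2E)-4-[2,5-bis(tert-butyldimethylsilyloxy)phenyl]-2-iodobut-2-en-1-yl]oxy}dimethylsilane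
Conditions: TBSCl, imidazole, CH2Cl2, 0 °C to rt
Reagents that add atoms: tert-butyldimethylsilyl chloride, CC(C)(C)[Si](C)(C)Cl
Why: Silylation of the primary allylic alcohol removes the acidic proton before metalation and leaves this oxygen free of acyl in step 10, with the same protecting group as on the phenols so that one deprotection serves all three.

Step 7
Reactants: 11 4-methylpent-3-enoic acid
Product: 12 N-methoxy-N,4-dimethylpent-3-enamide
Conditions: MeNH(OMe)·HCl, EDC·HCl, N-methylmorpholine, CH2Cl2, 0 °C to rt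
Reagents that add atoms: N,O-dimethylhydroxylamine hydrochloride, CNOC.Cl
Why: Carbodiimide amidation under mild base should give the Weinreb amide without moving the β,γ-alkene into conjugation.

Step 8
Reactants: 10 tert-butyl{[(2E)-4-[2,5-bis(tert-butyldimethylsilyloxy)phenyl]-2-iodobut-2-en-1-yl]oxy}dimethylsilane; 12 N-methoxy-N,4-dimethylpent-3-enamide
Product: 14 (2E)-1-[2,5-bis(tert-butyldimethylsilyloxy)phenyl]-3-[(tert-butyldimethylsilyloxy)methyl]-7-methylocta-2,6-dien-4-one, via vinyllithium 13 (not isolated)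
Conditions: t-BuLi (2.05 equiv), Et2O, −78 °C; then 12 (1.2 equiv), −78 to −40 °C; AcOH, −78 °C
Reagents that add atoms: none
Why: Iodine–lithium exchange keeps the alkene geometry at −78 °C, the Weinreb ketone synthesis stops at the ketone without over-addition, and the cold acetic acid quench avoids base-induced movement of either alkene.

Step 9
Reactants: 14 (2E)-1-[2,5-bis(tert-butyldimethylsilyloxy)phenyl]-3-[(tert-butyldimethylsilyloxy)methyl]-7-methylocta-2,6-dien-4-one
Product: 15 (2E,4R)-1-[2,5-bis(tert-butyldimethylsilyloxy)phenyl]-3-[(tert-butyldimethylsilyloxy)methyl]-7-methylocta-2,6-dien-4-ol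
Conditions: (S)-Me-CBS (0.3 equiv), catecholborane (1.8 equiv), toluene, −78 °C; MeOH, then pH 7 buffer
Reagents that add atoms: none
Why: In this Corey–Bakshi–Shibata reduction the α-branched alkenyl group acts as the large substituent and the CH2 chain as the small one, so the (S)-catalyst should deliver hydride in the sense that turns acetophenone into (R)-1-phenylethanol and set the (R)-carbinol, while catecholborane leaves the alkenes alone.

Step 10
Reactants: 15 (2E,4R)-1-[2,5-bis(tert-butyldimethylsilyloxy)phenyl]-3-[(tert-butyldimethylsilyloxy)methyl]-7-methylocta-2,6-dien-4-ol; 16 (R)-2-methylbutanoic acid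
Product: 17 (2E,4R)-1-[2,5-bis(tert-butyldimethylsilyloxy)phenyl]-3-[(tert-butyldimethylsilyloxy)methyl]-7-methylocta-2,6-dien-4-yl (2R)-2-methylbutanoate
Conditions: DCC, DMAP (0.1 equiv), CH2Cl2, 0 °C to rt
Reagents that add atoms: none
Why: Steglich esterification acylates the only free hydroxyl with retention at the carbinol carbon, and at 0 °C with catalytic DMAP the α-centre of the acid should not epimerise.

Step 11
Reactants: 17 (2E,4R)-1-[2,5-bis(tert-butyldimethylsilyloxy)phenyl]-3-[(tert-butyldimethylsilyloxy)methyl]-7-methylocta-2,6-dien-4-yl (2R)-2-methylbutanoate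
Product: 18 (2E,4R)-1-(2,5-dihydroxyphenyl)-3-(hydroxymethyl)-7-methylocta-2,6-dien-4-yl (2R)-2-methylbutanoate
Conditions: TBAF/AcOH (1:1, 5 equiv), THF, 0 °C to rt, argon
Reagents that add atoms: none
Why: Fluoride-mediated desilylation cleaves the two aryl silyl ethers quickly and the primary one more slowly, and the acetic acid buffer should suppress both 1,3-acyl shift to the freed primary hydroxyl and air oxidation of the hydroquinone.

Step 12
Reactants: 18 (2E,4R)-1-(2,5-dihydroxyphenyl)-3-(hydroxymethyl)-7-methylocta-2,6-dien-4-yl (2R)-2-methylbutanoate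
Product: 25 (1R)-1-[5-(2,5-dihydroxyphenyl)furan-3-yl]-4-methylpent-3-en-1-yl (2R)-2-methylbutanoate (target), via allylquinone 19 (not isolated), via quinone methide 20 (not isolated), via dihydrofuran 21 (not isolated), via dihydrofuranylquinone 22 (not isolated), via furanylidene quinone methide 23 (not isolated), via furylquinone 24 (not isolated)
Conditions: Ag2O (3.3 equiv), (CF3)2CHOH/CH2Cl2 (1:4), rt, dark, argon; then aq. Na2S2O4, EtOAc
Reagents that add atoms: none
Why: Proposed new method: silver(I) oxide should oxidise hydroquinone 18 to allylquinone 19, whose benzylic C–H (allylic and vinylogous to a quinone carbonyl) tautomerises to the ortho-quinone methide 20, and the primary hydroxyl, held cis to the methide carbon by the E alkene, adds there (oxa-Michael, O1–C2 bond) to return the hydroquinone as 2,5-dihydrofuran 21. Re-oxidation to 22, tautomerisation to the furanylidene quinone methide 23 and a prototropic shift from C5 aromatise the ring, the excess oxidant carries the arylfuran on to furylquinone 24, and the dithionite work-up reduces 24 to 25. The closest known reaction types are the tautomerisation of allyl- and prenylquinones to quinone methides that are trapped by an internal oxygen (chromenol formation), the conjugate addition of alcohols to ortho-quinone methides and the oxidative aromatisation of 2-aryl-2,5-dihydrofurans. The furan ring closes in a 5-exo-trig mode with respect to the methide C=C bond, the cis C3=C4 alkene lying inside the ring and turning out of conjugation as the oxygen approaches. The C2 stereocentre of 21 forms without control and is erased on aromatisation, while the carbinol and acyl centres are not touched. The step needs hydroxyl attack to outrun oxa-6π closure of 20 to a 2H-chromene; this rests on the cis hydroxymethyl group (which can reach the methide carbon from either methide geometry, whereas electrocyclisation needs the Z methide), on the acyloxy carbon being trans and unable to close, and on the non-nucleophilic, hydrogen-bond-donating fluoroalcohol that activates the methide carbonyl without competing for it.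

**Compound list**

1 | 2,5-dihydroxybenzaldehyde | O=Cc1cc(O)ccc1O | starting material
2 | 2,5-bis(tert-butyldimethylsilyloxy)benzaldehyde | O=Cc1cc(O[Si](C)(C)C(C)(C)C)ccc1O[Si](C)(C)C(C)(C)C | intermediate
3 | [2,5-bis(tert-butyldimethylsilyloxy)phenyl]methanol | OCc1cc(O[Si](C)(C)C(C)(C)C)ccc1O[Si](C)(C)C(C)(C)C | intermediate
4 | 2-(bromomethyl)-1,4-bis(tert-butyldimethylsilyloxy)benzene | BrCc1cc(O[Si](C)(C)C(C)(C)C)ccc1O[Si](C)(C)C(C)(C)C | intermediate
5 | propargyl alcohol (prop-2-yn-1-ol) | C#CCO | starting material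
6 | dimagnesium salt of propargyl alcohol, BrMg–C≡C–CH2–OMgBr (formed in the flask) | Br[Mg]C#CCO[Mg]Br | intermediate
7 | 4-[2,5-bis(tert-butyldimethylsilyloxy)phenyl]but-2-yn-1-ol | OCC#CCc1cc(O[Si](C)(C)C(C)(C)C)ccc1O[Si](C)(C)C(C)(C)C | intermediate
8 | (E)-4-[2,5-bis(tert-butyldimethylsilyloxy)phenyl]-2-(tributylstannyl)but-2-en-1-ol (formed in the flask; Sn trans to the benzylic CH2) | CCCC[Sn](CCCC)(CCCC)/C(CO)=C/Cc1cc(O[Si](C)(C)C(C)(C)C)ccc1O[Si](C)(C)C(C)(C)C | intermediate
9 | (E)-4-[2,5-bis(tert-butyldimethylsilyloxy)phenyl]-2-iodobut-2-en-1-ol (I trans to the benzylic CH2, CH2OH cis to it) | OC/C(I)=C\Cc1cc(O[Si](C)(C)C(C)(C)C)ccc1O[Si](C)(C)C(C)(C)C | intermediate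
10 | tert-butyl{[(2E)-4-[2,5-bis(tert-butyldimethylsilyloxy)phenyl]-2-iodobut-2-en-1-yl]oxy}dimethylsilane | CC(C)(C)[Si](C)(C)OC/C(I)=C\Cc1cc(O[Si](C)(C)C(C)(C)C)ccc1O[Si](C)(C)C(C)(C)C | intermediate
11 | 4-methylpent-3-enoic acid | CC(C)=CCC(=O)O | starting material
12 | N-methoxy-N,4-dimethylpent-3-enamide | CON(C)C(=O)CC=C(C)C | intermediate
13 | (2Z)-4-[2,5-bis(tert-butyldimethylsilyloxy)phenyl]-1-(tert-butyldimethylsilyloxy)but-2-en-2-yllithium (formed in the flask; geometry of 10 retained, Li trans to the benzylic CH2) | [Li]/C(CO[Si](C)(C)C(C)(C)C)=C/Cc1cc(O[Si](C)(C)C(C)(C)C)ccc1O[Si](C)(C)C(C)(C)C | intermediate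
14 | (2E)-1-[2,5-bis(tert-butyldimethylsilyloxy)phenyl]-3-[(tert-butyldimethylsilyloxy)methyl]-7-methylocta-2,6-dien-4-one | CC(C)=CCC(=O)/C(CO[Si](C)(C)C(C)(C)C)=C/Cc1cc(O[Si](C)(C)C(C)(C)C)ccc1O[Si](C)(C)C(C)(C)C | intermediate
15 | (2E,4R)-1-[2,5-bis(tert-butyldimethylsilyloxy)phenyl]-3-[(tert-butyldimethylsilyloxy)methyl]-7-methylocta-2,6-dien-4-ol | O[C@H](CC=C(C)C)/C(CO[Si](C)(C)C(C)(C)C)=C/Cc1cc(O[Si](C)(C)C(C)(C)C)ccc1O[Si](C)(C)C(C)(C)C | intermediate
16 | (R)-2-methylbutanoic acid | CC[C@@H](C)C(=O)O | starting material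
17 | (2E,4R)-1-[2,5-bis(tert-butyldimethylsilyloxy)phenyl]-3-[(tert-butyldimethylsilyloxy)methyl]-7-methylocta-2,6-dien-4-yl (2R)-2-methylbutanoate | CC[C@@H](C)C(=O)O[C@H](CC=C(C)C)/C(CO[Si](C)(C)C(C)(C)C)=C/Cc1cc(O[Si](C)(C)C(C)(C)C)ccc1O[Si](C)(C)C(C)(C)C | intermediate
18 | (2E,4R)-1-(2,5-dihydroxyphenyl)-3-(hydroxymethyl)-7-methylocta-2,6-dien-4-yl (2R)-2-methylbutanoate (key-step precursor) | CC[C@@H](C)C(=O)O[C@H](CC=C(C)C)/C(CO)=C/Cc1cc(O)ccc1O | intermediate
19 | (2E,4R)-1-(3,6-dioxocyclohexa-1,4-dien-1-yl)-3-(hydroxymethyl)-7-methylocta-2,6-dien-4-yl (2R)-2-methylbutanoate (allylquinone, formed in the flask) | CC[C@@H](C)C(=O)O[C@H](CC=C(C)C)/C(CO)=C/CC1=CC(=O)C=CC1=O | intermediate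
20 | (4R)-1-(3-hydroxy-6-oxocyclohexa-2,4-dien-1-ylidene)-3-(hydroxymethyl)-7-methylocta-2,6-dien-4-yl (2R)-2-methylbutanoate (ortho-quinone methide, formed in the flask; methide geometry not fixed) | CC[C@@H](C)C(=O)O[C@H](CC=C(C)C)/C(CO)=C/C=C1C=C(O)C=CC1=O | intermediate
21 | (1R)-1-[5-(2,5-dihydroxyphenyl)-2,5-dihydrofuran-3-yl]-4-methylpent-3-en-1-yl (2R)-2-methylbutanoate (formed in the flask; both epimers at the aryl-bearing ring carbon) | CC[C@@H](C)C(=O)O[C@H](CC=C(C)C)C1=CC(c2cc(O)ccc2O)OC1 | intermediate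
22 | (1R)-1-[5-(3,6-dioxocyclohexa-1,4-dien-1-yl)-2,5-dihydrofuran-3-yl]-4-methylpent-3-en-1-yl (2R)-2-methylbutanoate (formed in the flask) | CC[C@@H](C)C(=O)O[C@H](CC=C(C)C)C1=CC(C2=CC(=O)C=CC2=O)OC1 | intermediate
23 | (1R)-1-[5-(3-hydroxy-6-oxocyclohexa-2,4-dien-1-ylidene)-2,5-dihydrofuran-3-yl]-4-methylpent-3-en-1-yl (2R)-2-methylbutanoate (formed in the flask) | CC[C@@H](C)C(=O)O[C@H](CC=C(C)C)C1=CC(=C2C=C(O)C=CC2=O)OC1 | intermediate
24 | (1R)-1-[5-(3,6-dioxocyclohexa-1,4-dien-1-yl)furan-3-yl]-4-methylpent-3-en-1-yl (2R)-2-methylbutanoate (furylquinone, formed in the flask) | CC[C@@H](C)C(=O)O[C@H](CC=C(C)C)c1coc(C2=CC(=O)C=CC2=O)c1 | intermediate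
25 | (1R)-1-[5-(2,5-dihydroxyphenyl)furan-3-yl]-4-methylpent-3-en-1-yl (2R)-2-methylbutanoate | CC[C@@H](C)C(=O)O[C@H](CC=C(C)C)c1coc(-c2cc(O)ccc2O)c1 | target

**Count and risks**

Total step count: 12. Longest linear sequence: 11 (steps 1–6 and 8–12; step 7 is a one-step side branch).

Steps most likely to fail:

1. Step 12 (proposed new method). The quinone methide may close through its own carbonyl oxygen onto the far alkene carbon (oxa-6π electrocyclisation) faster than the hydroxymethyl oxygen reaches the methide carbon, or the quinone may not tautomerise at all in the fluoroalcohol. The fallback builds the arylfuran by cross-coupling with known chemistry; it sets out from amide 12 (with acid 16) and comes back to the route at target 25. 3-Bromofuran is lithiated (n-BuLi, THF, −78 °C) and acylated with 12 to give 1-(furan-3-yl)-4-methylpent-3-en-1-one F1. (S)-Me-CBS/catecholborane reduction should give (R)-1-(furan-3-yl)-4-methylpent-3-en-1-ol F2, and DCC/DMAP esterification with 16 gives (R)-1-(furan-3-yl)-4-methylpent-3-en-1-yl (R)-2-methylbutanoate F3. Iridium-catalysed C–H borylation ([Ir(OMe)(cod)]2, dtbpy, B2pin2) at the unhindered α-position gives the pinacol boronate F4. Suzuki–Miyaura coupling (Pd(dppf)Cl2, K3PO4, dioxane/water) with 2-bromo-1,4-bis(tert-butyldimethylsilyloxy)benzene F5 (from bromohydroquinone, TBSCl and imidazole) gives the bis-silyl ether of the target F6, and TBAF/AcOH then gives 25.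

2. Step 5. Regiocontrol of the hydrostannation may be poor, with tin delivered to the benzyl-bearing alkyne carbon, because both alkyne substituents are CH2 groups. The fallback moves the hydrostannation to a 2-ynoate, where the ester fixes the regiochemistry; it sets out from bromide 4 and comes back at iodo alcohol 9. Copper-catalysed coupling of 4 with ethynylmagnesium bromide gives 1,4-bis(tert-butyldimethylsilyloxy)-2-(prop-2-yn-1-yl)benzene F7. Lithiation of the terminal alkyne (LiHMDS, THF, −78 °C) and methyl chloroformate give methyl 4-[2,5-bis(tert-butyldimethylsilyloxy)phenyl]but-2-ynoate F8. Pd(PPh3)4-catalysed hydrostannation, which on 2-ynoates places tin α to the ester by syn addition, gives methyl (E)-4-[2,5-bis(tert-butyldimethylsilyloxy)phenyl]-2-(tributylstannyl)but-2-enoate F9. Iodine gives methyl (E)-4-[2,5-bis(tert-butyldimethylsilyloxy)phenyl]-2-iodobut-2-enoate F10, and DIBAL-H (CH2Cl2, −78 °C) reduces the ester to 9.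

3. Step 8. The vinyllithium may deprotonate the doubly activated CH2 of the amide instead of adding to it, or lose silanolate by β-elimination before it is trapped. The fallback uses a non-basic organochromium addition to an aldehyde followed by oxidation; it sets out from iodide 10 and comes back at enone 14. Nozaki–Hiyama–Kishi coupling (CrCl2, cat. NiCl2, DMF/DMSO, rt) of 10 with 4-methylpent-3-enal F11 (Dess–Martin oxidation of 4-methylpent-3-en-1-ol, used at once) gives the racemic alcohol (2E)-1-[2,5-bis(tert-butyldimethylsilyloxy)phenyl]-3-[(tert-butyldimethylsilyloxy)methyl]-7-methylocta-2,6-dien-4-ol F12, and Dess–Martin oxidation of F12 gives 14.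

**Further compounds**

F1 | step 12 | 1-(furan-3-yl)-4-methylpent-3-en-1-one | CC(C)=CCC(=O)c1ccoc1
F2 | step 12 | (R)-1-(furan-3-yl)-4-methylpent-3-en-1-ol | O[C@H](CC=C(C)C)c1ccoc1
F3 | step 12 | (R)-1-(furan-3-yl)-4-methylpent-3-en-1-yl (R)-2-methylbutanoate | CC[C@@H](C)C(=O)O[C@H](CC=C(C)C)c1ccoc1
F4 | step 12 | (R)-4-methyl-1-[5-(4,4,5,5-tetramethyl-1,3,2-dioxaborolan-2-yl)furan-3-yl]pent-3-en-1-yl (R)-2-methylbutanoate | CC[C@@H](C)C(=O)O[C@H](CC=C(C)C)c1coc(B2OC(C)(C)C(C)(C)O2)c1
F5 | step 12 | 2-bromo-1,4-bis(tert-butyldimethylsilyloxy)benzene | Brc1cc(O[Si](C)(C)C(C)(C)C)ccc1O[Si](C)(C)C(C)(C)C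
F6 | step 12 | (R)-1-{5-[2,5-bis(tert-butyldimethylsilyloxy)phenyl]furan-3-yl}-4-methylpent-3-en-1-yl (R)-2-methylbutanoate | CC[C@@H](C)C(=O)O[C@H](CC=C(C)C)c1coc(-c2cc(O[Si](C)(C)C(C)(C)C)ccc2O[Si](C)(C)C(C)(C)C)c1
F7 | step 5 | 1,4-bis(tert-butyldimethylsilyloxy)-2-(prop-2-yn-1-yl)benzene | C#CCc1cc(O[Si](C)(C)C(C)(C)C)ccc1O[Si](C)(C)C(C)(C)C
F8 | step 5 | methyl 4-[2,5-bis(tert-butyldimethylsilyloxy)phenyl]but-2-ynoate | COC(=O)C#CCc1cc(O[Si](C)(C)C(C)(C)C)ccc1O[Si](C)(C)C(C)(C)C
F9 | step 5 | methyl (E)-4-[2,5-bis(tert-butyldimethylsilyloxy)phenyl]-2-(tributylstannyl)but-2-enoate | COC(=O)/C([Sn](CCCC)(CCCC)CCCC)=C\Cc1cc(O[Si](C)(C)C(C)(C)C)ccc1O[Si](C)(C)C(C)(C)C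
F10 | step 5 | methyl (E)-4-[2,5-bis(tert-butyldimethylsilyloxy)phenyl]-2-iodobut-2-enoate | COC(=O)/C(I)=C\Cc1cc(O[Si](C)(C)C(C)(C)C)ccc1O[Si](C)(C)C(C)(C)C
F11 | step 8 | 4-methylpent-3-enal | CC(C)=CCC=O
F12 | step 8 | (2E)-1-[2,5-bis(tert-butyldimethylsilyloxy)phenyl]-3-[(tert-butyldimethylsilyloxy)methyl]-7-methylocta-2,6-dien-4-ol (racemic) | CC(C)=CCC(O)/C(CO[Si](C)(C)C(C)(C)C)=C/Cc1cc(O[Si](C)(C)C(C)(C)C)ccc1O[Si](C)(C)C(C)(C)C
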